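**Plan**

- The target carries, on the arene, a carbon bearing OH and two acyloxymethyl arms: the isopropyl group of thymol methyl ether oxygenated at all three carbons. The alkene 2-isopropenyl-5-methylanisole (3) already holds the full ten-carbon skeleton, and its 1,1-disubstituted C=C has one allylic position only, the methyl group.
- Retrosynthesis: cut one CH2–O ester bond of 10 with closure of an oxirane (to glycidyl ester 8), then the acyl C–O bond (to epoxy alcohol 6), then all three C–O bonds of 6 (to 3 and O2), and last the aryl–alkenyl C–C bond (to 1 and 2).
- Forward: a Suzuki coupling joins the chain; photooxygenation with titanium makes the only ring of the route, the oxirane, together with the CH2OH group; acylation follows; carboxylate opening at the oxirane CH2 turns the ring into the second ester arm.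
- Stereochemistry: none has to be controlled (see remark).

Key step: step 2

Remark: the carbinol carbon of the target bears two identical isobutyryloxymethyl groups, so the target is achiral and the given SMILES describes one compound; intermediates 6 and 8 are racemic and their stereocentre disappears on ring opening.

**Route**

Step 1
Reactants: 1 1-bromo-2-methoxy-4-methylbenzene; 2 4,4,5,5-tetramethyl-2-(prop-1-en-2-yl)-1,3,2-dioxaborolane (isopropenylboronic acid pinacol ester)
Product: 3 2-methoxy-4-methyl-1-(prop-1-en-2-yl)benzene (2-isopropenyl-5-methylanisole)
Conditions: Pd(dppf)Cl2·CH2Cl2 (3 mol%), K2CO3, 1,4-dioxane/H2O 4:1, 85 °C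
Reagents that add atoms: isopropenylboronic acid pinacol ester 2, C=C(C)B1OC(C)(C)C(C)(C)O1
Why: Suzuki–Miyaura coupling of an aryl bromide with an alkenyl pinacol boronate is routine, tolerates the ortho-methoxy group and creates no stereocentre.

Step 2
Reactants: 3 2-methoxy-4-methyl-1-(prop-1-en-2-yl)benzene; 4 dioxygen
Product: 6 [2-(2-methoxy-4-methylphenyl)oxiran-2-yl]methanol (racemic), via 2-(2-methoxy-4-methylphenyl)prop-2-en-1-yl hydroperoxide 5 (not isolated)
Conditions: O2, TPP (0.5 mol%), hν (sodium lamp or white LED), Ti(OiPr)4 (10 mol%), 4 Å MS, CH2Cl2, −10 °C; then aq. Na2SO4/Et2O, Celite; Et3N-deactivated SiO2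
Reagents that add atoms: dioxygen 4, O=O
Why: Sensitised irradiation generates singlet oxygen, which bonds to the terminal alkene carbon of 3 while removing a hydrogen from the methyl group, the only allylic position (Schenck ene reaction through a perepoxide-like transition state), to give the transposed 2-arylallyl hydroperoxide 5. Titanium exchanges isopropoxide for 5 and for allylic alkoxide, and the bound peroxide passes its distal oxygen to the C=C of a titanium-bound allyl alkoxide as in a Sharpless epoxidation, each donor molecule becoming the next acceptor, so that every molecule of 5 should end as 6 with both atoms of O2 retained; the closest known reaction type is the one-pot titanium-catalysed photooxygenation of alkenes to epoxy alcohols. The oxirane is closed by concerted electrophilic oxygen-atom transfer ([2+1] addition through a spiro transition state), not by a nucleophilic displacement. Its quaternary carbon is the only new stereocentre and, with nothing chiral present, 6 forms as the racemate, which is immaterial because this carbon becomes the achiral carbinol carbon of 10. The step needs the ene pathway to beat [2+2] addition (dioxetane, then cleavage to the aryl methyl ketone) and [4+2] addition across the styrene unit: the ortho-methoxy group twists the arene out of the alkene plane, so the styrene diene cannot become coplanar, while the methyl C–H bonds stay accessible. The acid-labile benzylic oxirane should be spared by the catalytic titanium loading, molecular sieves, low temperature and non-acidic work-up.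

Step 3
Reactants: 6 [2-(2-methoxy-4-methylphenyl)oxiran-2-yl]methanol (racemic); 7 2-methylpropanoic anhydride (isobutyric anhydride)
Product: 8 [2-(2-methoxy-4-methylphenyl)oxiran-2-yl]methyl 2-methylpropanoate (racemic)
Conditions: (iPrCO)2O, Et3N, DMAP (5 mol%), CH2Cl2, 0 °C
Reagents that add atoms: isobutyric anhydride 7, CC(C)C(=O)OC(=O)C(C)C
Why: DMAP-catalysed acylation of a primary alcohol under basic, chloride-free conditions should leave the oxirane untouched and gives a glycidyl ester that is easier to handle than the free epoxy alcohol.

Step 4
Reactants: 8 [2-(2-methoxy-4-methylphenyl)oxiran-2-yl]methyl 2-methylpropanoate (racemic); 9 2-methylpropanoic acid (isobutyric acid)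
Product: 10 2-hydroxy-2-(2-methoxy-4-methylphenyl)propane-1,3-diyl bis(2-methylpropanoate) (target, achiral)
Conditions: iPrCO2H (3 equiv), Cs2CO3 (1 equiv), DMF, 70 °C
Reagents that add atoms: isobutyric acid 9, CC(C)C(=O)O
Why: Caesium isobutyrate formed in the flask opens the 2,2-disubstituted oxirane by SN2 attack at its unsubstituted CH2 carbon (the glycidyl ester plus carboxylic acid route to 1,3-diacylglycerols); the remaining free acid protonates the tertiary alkoxide, the carboxylate buffer suppresses benzylic ionisation, and the stereocentre vanishes as the second identical arm is formed.

**Compound list**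

1 | 1-bromo-2-methoxy-4-methylbenzene | COc1cc(C)ccc1Br | starting material
2 | 4,4,5,5-tetramethyl-2-(prop-1-en-2-yl)-1,3,2-dioxaborolane | C=C(C)B1OC(C)(C)C(C)(C)O1 | starting material
3 | 2-methoxy-4-methyl-1-(prop-1-en-2-yl)benzene | C=C(C)c1ccc(C)cc1OC | intermediate
4 | dioxygen | O=O | starting material
5 | 2-(2-methoxy-4-methylphenyl)prop-2-en-1-yl hydroperoxide | C=C(COO)c1ccc(C)cc1OC | intermediate (not isolated)
6 | [2-(2-methoxy-4-methylphenyl)oxiran-2-yl]methanol, racemic | COc1cc(C)ccc1C1(CO)CO1 | intermediate
7 | 2-methylpropanoic anhydride | CC(C)C(=O)OC(=O)C(C)C | starting material
8 | [2-(2-methoxy-4-methylphenyl)oxiran-2-yl]methyl 2-methylpropanoate, racemic | COc1cc(C)ccc1C1(COC(=O)C(C)C)CO1 | intermediate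
9 | 2-methylpropanoic acid | CC(C)C(=O)O | starting material
10 | 2-hydroxy-2-(2-methoxy-4-methylphenyl)propane-1,3-diyl bis(2-methylpropanoate), achiral | COc1cc(C)ccc1C(O)(COC(=O)C(C)C)COC(=O)C(C)C | target

**Step count**

Total steps: 4. Longest linear sequence: 4 steps (1 → 3 → 6 → 8 → 10).

**Steps most likely to fail**

Step 2. The ene reaction of a 1,1-disubstituted, arene-twisted alkene may be too slow. Sensitiser bleaching, dioxetane cleavage to the aryl methyl ketone, or titanium-induced opening and rearrangement of the benzylic oxirane could then take over. The fallback sets out from 3 and returns at 6. The allylic methyl group would be hydroxylated with catalytic SeO2 and t-BuOOH in CH2Cl2 (ene reaction followed by [2,3]-sigmatropic shift) to give 2-(2-methoxy-4-methylphenyl)prop-2-en-1-ol F1. Hydroxyl-directed epoxidation of this allylic alcohol with VO(acac)2 and t-BuOOH in CH2Cl2 at 0 °C should then deliver 6.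

Step 4. Displacement at an oxirane CH2 that sits next to a fully substituted carbon may be sluggish at a temperature the substrate tolerates. Ionisation of the electron-rich benzylic C–O bond, with hydride shift to an aldehyde or elimination, could then compete. The fallback sets out from 6, bypasses 8 and returns at 10. The oxirane would be opened with aqueous KOH in DMSO at 70 °C to 2-(2-methoxy-4-methylphenyl)propane-1,2,3-triol F2. Attack at either oxirane carbon, and the degenerate Payne rearrangement, lead to this same triol, so regiochemistry no longer matters. Both primary hydroxyls would then be acylated with isobutyryl chloride (2.1 equiv) and 2,4,6-collidine in CH2Cl2 at −40 to 0 °C, the hindered tertiary benzylic hydroxyl staying free, to give 10.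

Step 3. The oxirane may be lost during acylation or purification, through opening by carboxylate or acid traces or rearrangement on silica. The fallback sets out from 6 and returns at 10, with the order of events reversed so that the epoxy alcohol is never acylated. Crude 6 would be heated with isobutyric acid and Cs2CO3 in DMF, opening the oxirane at CH2 to 2,3-dihydroxy-2-(2-methoxy-4-methylphenyl)propyl 2-methylpropanoate F3. The remaining primary hydroxyl would then be acylated selectively with isobutyryl chloride (1.05 equiv) and 2,4,6-collidine in CH2Cl2 at −40 °C to give 10.

**Further compounds**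

F1 | step 2 | 2-(2-methoxy-4-methylphenyl)prop-2-en-1-ol | C=C(CO)c1ccc(C)cc1OC
F2 | step 4 | 2-(2-methoxy-4-methylphenyl)propane-1,2,3-triol | COc1cc(C)ccc1C(O)(CO)CO
F3 | step 3 | 2,3-dihydroxy-2-(2-methoxy-4-methylphenyl)propyl 2-methylpropanoate (racemic) | COc1cc(C)ccc1C(O)(CO)COC(=O)C(C)C
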